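In a one-step world each hand of the racemate keeps to itself, so left-handed product P plus left-handed substrate R stays at half of the charge. That plain kinetic resolution is my zero.

| setting | blue | flask |
|---|---|---|
| left-handed substrate | 0.49 M | 0.49 M |
| right-handed substrate | 0.49 M | 0.49 M |
| coupling partner | 1.47 M | 1.47 M |
| temperature | 90 °C | 90 °C |
| remark | the very flask that is asked about, followed so far |  |
| time |  | 3.0 h |

- blue (time / min: left-handed product / %, left-handed substrate / %): 12.0: 22.8, 23.2; 40.0: 38.6, 7.8; 60.0: 42.6, 4.1; 90.0: 45.5, 4.1; 150: 50.9, 1.9

(each reading ± 0.5 percentage points)

- midnight: at 3.0 h add coupling partner, 50.0% of the amount charged, then wait 6.0 h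
- dawn: at 3.0 h raise the temperature by 25 K, then wait 6.0 h
- spring: at 3.0 h take out 90% of the left-handed product then present, then wait 6.0 h
- noon: change nothing and wait 6.0 h more

- coupling partner is single-handed; left-handed substrate and right-handed substrate are mirror images of each other, charged as a racemate, each of them at the stated concentration
- left-handed product that was removed still counts
- the numbers in the tables scatter by 0.5 percentage points (one standard deviation)
- additions bring no volume worth counting
- the earlier runs do not show what temperature does; that part of a forecast is a guess
- the handed part of coupling partner does not stay in what it makes, so the products of the two hands are mirror images too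

1. left-handed product, in percent of the left-handed substrate and right-handed substrate together first charged, at 3.0 h
2. the option that brings most further left-handed product ("none" if no option brings more than 2 percentage points) (midnight / dawn / spring / noon / none)
3. left-handed product present, with what was taken out counted in, in percent of the left-handed substrate and right-handed substrate together first charged, after midnight
4. left-handed product present, with what was taken out counted in, in percent of the left-handed substrate and right-handed substrate together first charged, after noon

I measure this flask from that zero by the crossing X, which is P + R minus that half, in percent of the racemate charged; in the blue run it is 2.8 percentage points at 150 min. It was −4 points at 12.0 min, so it has risen by 6.8 points against a scatter of 0.5 points per reading, and substrate has reached the left hand from the right.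

For this flask after noon, my bracket starts wide: the floor is the last reading, 50.9%, and the ceiling is the whole racemate charged. To tighten it, I assume that the slope of P falls as R falls. R gives a decay time of 117 min from the readings at 60.0 min and 150 min, but 78.0 min from those at 90.0 min and 150 min. The last slope of P times these times puts P between 57.9% and 61.4%, so X ends between 7.9 points and 11 points. Held unchanged, that slope gives 53.6% at 3.0 h, which I read as an upper figure.

The forecast gives 53.2% now, 69% after midnight, 68% after noon and dawn as the best option, with the wait reckoned “with the right-handed pool decaying and some leakage to right-handed product”, and its noon figure stands above my bracket.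

    coupling partner + left-handed substrate → left-handed product (k = 7.70 × 10⁻⁴ L mol⁻¹ s⁻¹, Ea = 78.0 kJ mol⁻¹)
    coupling partner + right-handed substrate → right-handed product (k = 2.50 × 10⁻⁴ L mol⁻¹ s⁻¹, Ea = 65.0 kJ mol⁻¹)
    left-handed substrate ⇌ achiral form (K = 1.10, k = 1.60 × 10⁻⁴ s⁻¹, Ea = 121 kJ mol⁻¹, ΔH = −42.0 kJ mol⁻¹)
    right-handed substrate ⇌ achiral form (K = 1.10, k = 1.60 × 10⁻⁴ s⁻¹, Ea = 121 kJ mol⁻¹, ΔH = −42.0 kJ mol⁻¹)
    coupling partner ⇌ dormant form (K = 0.140, k = 3.50 × 10⁻⁴ s⁻¹, Ea = 100 kJ mol⁻¹, ΔH = −1.00 kJ mol⁻¹)
    (constants at 90 °C)

This flask gives 52.2% now, and dawn is best at 9.4 points, against 6.7 points for noon. Midnight ends at 58.6% and noon at 58.9%, inside the bracket. At 180 min this flask already holds 34.1% right-handed product, more than the right-handed substrate and achiral form together, and its crossing is 4.1 points. The neighbour flask kept at 65 °C has 34.8% left-handed product and 13.0% left-handed substrate at 180 min, so its crossing is still below zero, at −2.2 points.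

Readings and results stem from a simulated flask for substances that don't exist, and the scatter is random.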